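(The numbers belong to no real substance; the rest is arithmetic.)

Late in this flask, what I want to know is how much right-handed substrate stands once the left-handed substrate has thinned out, and that can be had by hand.

    coupling partner + catalyst + left-handed substrate → catalyst + left-handed product (k1 = 6.99 M⁻² min⁻¹)
    coupling partner + catalyst + right-handed substrate → catalyst + right-handed product (k2 = 0.0609 M⁻² min⁻¹)
    solid reagent ⇌ coupling partner, rate k3*(cs3 - [coupling partner]) while solid is left; crystals form when [coupling partner] > cs3 (cs3 = 19 mM, k3 = 5.20 × 10⁻⁴ min⁻¹)

left-handed substrate 33 mM; solid reagent 49.5 mM; catalyst 2.4 mM; right-handed substrate 33 mM; time 15 d

- catalyst is single-handed; left-handed substrate and right-handed substrate are mirror images of each other, charged as a racemate, each of them at the stated concentration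
- solid, in amounts per volume of the solution: solid reagent
- at the start none of the solid reagent is in solution
- the reaction counts as stopped when no species that holds the left-handed substrate and right-handed substrate together changes by six tenths of a point or more over the second half of the time
- run time (flask): 15 d

- the state of affairs at 15 d: stopped, and by what, or still going (for what has run out or reacted, a solid counts together with what of it has only dissolved) (it is still moving / the coupling partner has run out first / no working catalyst is left)
- share of the left-handed substrate and right-handed substrate together used up at 15 d
- left-handed product at 15 d, in percent of the left-handed substrate and right-handed substrate together charged
- right-handed substrate at 15 d, in percent of the left-handed substrate and right-handed substrate together charged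

Let r and u be the fractions of their charges of left-handed and right-handed substrate still there. Both steps carry the same coupling partner and catalyst, so dividing one rate by the other removes time and leaves ln r = s ln u, where s, the first rate constant over the second, is 115, the selectivity factor.

My first way uses s and a guess. If r is a hundredth, u is 0.961, and a guess wrong by a factor 10 moves u by 0.0201.

My second way is a clock that never uses the first rate constant. Solid feeds partner at k3 times the shortfall below solubility, so if the solid has gone, the summed shortfall over time is at least the charge over k3. Dissolving takes at least 3.48 d, but that minimum does not show the solid gone by 15 d: its charge is more than the solubility, so it can go only as partner is used up, and I assume that it has. The exponent for the right-handed substrate is then at most 0.0461, which gives a floor of u = 0.955.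

The two ways come from different constants and part by 0.00570. The clock cheats slightly, since it counts partner at solubility after the solid has gone. I commit to 47.7% for y_S, 49.7% for y_P and 52.0% for conv. If half of the right-handed loss falls in the second half of the time, that is 1.1 percentage points, above the 0.6 points of the stopping rule, so I say the flask is still moving.

The forecast, stepping the partner in blocks of time, gives conv 51.7%, y_P 49.6% and y_S 47.9%, and for the state at the end it says: it is still moving, in its words “so the reaction is still moving”. Its y_S stands slightly above mine.

The simulation gives it is still moving, with conv 51.7%, y_P 49.6% and y_S 47.9%. In this flask at 2.93 d the left-handed substrate has a half-life of 2.7 d by its step, short against 15 d, while s times that gives the right-handed substrate 307 d, long against it. The same s turns the 0.72% of left-handed charge left here into u = 95.8%, against 96% standing, and in the second flask, with 12 mM of solid reagent, it turns 64% left into 99.6%, against 99.6% standing.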